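**Plan**

1. The retrosynthesis first cuts the two acyl C–O bonds (pentanoate on the CH2O arm, isobutyrate on the phenol oxygen) and masks the three oxygens as a 4-methoxybenzyl ether, an aryl triisopropylsilyl ether and a benzylic tert-butyldimethylsilyl ether.
2. It then cuts the Cq–CH2 and CH2–O bonds of the oxirane together. The oxirane CH2 is one carbon held only by the fully substituted ring carbon Cq and the ring oxygen, so taking it out leaves an aryl ketone whose carbonyl carbon sits between a flat benzene ring and an sp3 CH2O arm.
3. Last, the aryl–C(=O) bond is cut, giving an aryllithium derived from methyl 4-bromo-3-hydroxybenzoate and the N-methoxy-N-methylamide of (4-methoxybenzyloxy)acetic acid.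
4. Forward: the arene is protected and reduced (steps 1–3), the amide is made (step 4), the ketone is joined (step 5), and the oxirane, the only ring formed, is closed by CH2 transfer from dimethylsulfoxonium methylide (step 6). Ether cleavage, pentanoylation, silyl-to-isobutyryl exchange at the phenol and final desilylation follow (steps 7–10).
5. The single stereocentre Cq (R in the target) is set in step 6 by LaLi3(binaphthoxide)3, which must send the CH2 to the Re face of the ketone; no later step breaks a bond at Cq.

Key step: step 6

Abbreviations: TBS = tert-butyldimethylsilyl, TIPS = triisopropylsilyl, PMB = 4-methoxybenzyl, DDQ = 2,3-dichloro-5,6-dicyano-1,4-benzoquinone, DMAP = 4-(dimethylamino)pyridine, TBAF = tetrabutylammonium fluoride.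

Remark (assumption): the antipode of the catalyst is chosen by shape analogy with aryl methyl ketones (arene in the place of phenyl, CH2OPMB in the place of methyl), i.e. the one that turns acetophenone into (R)-2-methyl-2-phenyloxirane. It is written as the (R)-binaphthoxide complex; the mirror-image complex is used instead if a small-scale trial shows the opposite sense.

**Route**

Step 1
Reactants: 1 methyl 4-bromo-3-hydroxybenzoate
Product: 2 methyl 4-bromo-3-(triisopropylsilyloxy)benzoate
Conditions: TIPSCl, imidazole, DMF, rt
Reagents that add atoms: triisopropylsilyl chloride, CC(C)[Si](Cl)(C(C)C)C(C)C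
Why: Imidazole-promoted O-silylation of an acidic phenol; the bulky TIPS group is chosen because it must resist silyl migration next to the aryllithium of step 5 and next to the alkoxides formed in steps 5 and 6.

Step 2
Reactants: 2 methyl 4-bromo-3-(triisopropylsilyloxy)benzoate
Product: 3 [4-bromo-3-(triisopropylsilyloxy)phenyl]methanol
Conditions: i-Bu2AlH (2.5 equiv), CH2Cl2, −78 → 0 °C; aq. potassium sodium tartrate
Reagents that add atoms: none
Why: Hydride reduction of a benzoate ester to the benzyl alcohol with i-Bu2AlH, which at or below 0 °C leaves the aryl bromide and the aryl silyl ether untouched.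

Step 3
Reactants: 3 [4-bromo-3-(triisopropylsilyloxy)phenyl]methanol
Product: 4 {[4-bromo-3-(triisopropylsilyloxy)benzyl]oxy}(tert-butyl)dimethylsilane
Conditions: TBSCl, imidazole, CH2Cl2, rt
Reagents that add atoms: tert-butyldimethylsilyl chloride, CC(C)(C)[Si](C)(C)Cl
Why: Standard imidazole-promoted silylation of a primary alcohol; an alkyl TBS ether is cleaved by fluoride more slowly than the phenolic TIPS ether, which fixes the order of the last two steps.

Step 4
Reactants: 5 4-methoxybenzyl alcohol; 6 2-chloro-N-methoxy-N-methylacetamide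
Product: 8 N-methoxy-2-[(4-methoxybenzyl)oxy]-N-methylacetamide, via sodium (4-methoxyphenyl)methanolate 7 (not isolated)
Conditions: NaH, THF, 0 °C; then 6, 0 °C → rt
Reagents that add atoms: none
Why: Williamson ether synthesis, in which the alkoxide displaces the carbonyl-activated primary chloride by an SN2 reaction faster than it attacks the N-methoxy-N-methylamide carbonyl.

Step 5
Reactants: 4 {[4-bromo-3-(triisopropylsilyloxy)benzyl]oxy}(tert-butyl)dimethylsilane; 8 N-methoxy-2-[(4-methoxybenzyl)oxy]-N-methylacetamide
Product: 11 1-[4-(tert-butyldimethylsilyloxymethyl)-2-(triisopropylsilyloxy)phenyl]-2-[(4-methoxybenzyl)oxy]ethan-1-one, via aryllithium 9 (not isolated), via lithium hemiaminal 10 (not isolated)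
Conditions: n-BuLi (1.05 equiv), THF, −78 °C; then 8, −78 → −40 °C; aq. NH4Cl
Reagents that add atoms: none
Why: Bromine–lithium exchange followed by a Weinreb ketone synthesis, in which the chelated tetrahedral lithium adduct 10 survives until the quench so that only one aryl group adds, while at −78 °C the TIPS group should stay on oxygen.

Step 6
Reactants: 11 1-[4-(tert-butyldimethylsilyloxymethyl)-2-(triisopropylsilyloxy)phenyl]-2-[(4-methoxybenzyl)oxy]ethan-1-one; 12 trimethylsulfoxonium iodide
Product: 15 (2R)-2-[4-(tert-butyldimethylsilyloxymethyl)-2-(triisopropylsilyloxy)phenyl]-2-{[(4-methoxybenzyl)oxy]methyl}oxirane, via dimethylsulfoxonium methylide 13 (not isolated), via betaine 14 (not isolated)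
Conditions: 12, NaH, THF, reflux; then the solution of 13 (1.2 equiv), 11, LaLi3[(R)-binaphthoxide]3 (5 mol %, from La(Oi-Pr)3, (R)-1,1'-bi-2-naphthol and n-BuLi), (2,4,6-(MeO)3C6H2)3P=O (5 mol %), 5 Å molecular sieves, THF, rt
Reagents that add atoms: none
Why: Proposed new method: the closest known reaction type is the LaLi3(binaphthoxide)3/triarylphosphine oxide-catalysed Corey–Chaykovsky epoxidation of aryl methyl ketones, and its extension to a ketone with CH2OPMB in place of methyl and an ortho-silyloxy group on the arene rests on the same two-centre activation, the Lewis acidic lanthanum binding the only carbonyl oxygen while a lithium binaphthoxide unit holds the ylide and the phosphine oxide tunes the coordination sphere. The nucleophilic CH2 of ylide 13 adds to the carbonyl carbon of 11 and forms the Cq–CH2 bond of betaine 14, whose alkoxide then displaces dimethyl sulfoxide from that CH2 and forms the CH2–O bond. The oxirane therefore closes by a 3-exo-tet intramolecular SN2 displacement. Cq is the only new stereocentre and is set under catalyst control in the C–C bond-forming addition, the binaphthoxide pocket being required to expose the Re face of the ketone, and the ring closure leaves Cq untouched. The step needs enantiofacial selectivity, which the substrate supports through the shape contrast between the flat ortho-substituted arene and the sp3 CH2O arm, the same contrast the catalyst reads between aryl and methyl. It also needs chemoselectivity, which is secured because 11 holds no electrophile other than the ketone (only silyl and benzyl-type ethers), the weakly basic sulfoxonium ylide should not enolise the α-alkoxy ketone, the bulky TIPS group resists transfer to the betaine alkoxide, and 1.2 equivalents of ylide at room temperature should stop short of ring expansion to the oxetane.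

Step 7
Reactants: 15 (2R)-2-[4-(tert-butyldimethylsilyloxymethyl)-2-(triisopropylsilyloxy)phenyl]-2-{[(4-methoxybenzyl)oxy]methyl}oxirane
Product: 16 {(2S)-2-[4-(tert-butyldimethylsilyloxymethyl)-2-(triisopropylsilyloxy)phenyl]oxiran-2-yl}methanol
Conditions: DDQ (1.3 equiv), CH2Cl2/aq. KH2PO4–K2HPO4 buffer (pH 7), 0 °C
Reagents that add atoms: none
Why: Oxidative cleavage of a 4-methoxybenzyl ether with DDQ (hydride abstraction from the anisyl CH2, then hydrolysis of the oxocarbenium ion) in a buffered two-phase medium that should keep the acid-sensitive aryl oxirane and both silyl ethers intact; no bond at Cq changes, and the descriptor becomes S only because CH2OH ranks below the oxirane CH2.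

Step 8
Reactants: 16 {(2S)-2-[4-(tert-butyldimethylsilyloxymethyl)-2-(triisopropylsilyloxy)phenyl]oxiran-2-yl}methanol
Product: 17 {(2R)-2-[4-(tert-butyldimethylsilyloxymethyl)-2-(triisopropylsilyloxy)phenyl]oxiran-2-yl}methyl pentanoate
Conditions: (n-BuCO)2O, Et3N, DMAP (cat.), CH2Cl2, 0 °C
Reagents that add atoms: pentanoic anhydride, CCCCC(=O)OC(=O)CCCC
Why: DMAP-catalysed acylation of a primary alcohol with an anhydride under mildly basic conditions that should not open the oxirane; the pentanoate goes on before the phenol ester exists, so an aryl ester never faces a free neighbouring hydroxyl, and the descriptor returns to R by ranking alone.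

Step 9
Reactants: 17 {(2R)-2-[4-(tert-butyldimethylsilyloxymethyl)-2-(triisopropylsilyloxy)phenyl]oxiran-2-yl}methyl pentanoate
Product: 19 5-(tert-butyldimethylsilyloxymethyl)-2-{(2R)-2-[(pentanoyloxy)methyl]oxiran-2-yl}phenyl 2-methylpropanoate, via caesium aryloxide 18 (not isolated)
Conditions: CsF (1.5 equiv), (i-PrCO)2O (3 equiv), DMF, 0 °C → rt
Reagents that add atoms: isobutyric anhydride, CC(C)C(=O)OC(=O)C(C)C
Why: Fluoride-mediated desilylative acylation, in which fluoride attacks the aryl silyl ether in preference to the primary alkyl TBS ether because aryloxide is much the better leaving group from silicon, and caesium aryloxide 18 should be acylated by the excess anhydride as fast as it forms, before it can attack the neighbouring oxirane.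

Step 10
Reactants: 19 5-(tert-butyldimethylsilyloxymethyl)-2-{(2R)-2-[(pentanoyloxy)methyl]oxiran-2-yl}phenyl 2-methylpropanoate
Product: 20 5-(hydroxymethyl)-2-{(2R)-2-[(pentanoyloxy)methyl]oxiran-2-yl}phenyl 2-methylpropanoate
Conditions: Et3N·3HF, THF, rt
Reagents that add atoms: none
Why: Fluoride cleavage of a primary TBS ether with the nearly neutral Et3N·3HF, which at room temperature should spare both esters (no base, hence no acyl transfer to the freed benzylic alcohol) and the aryl oxirane, now attached to a less electron-rich, acyloxy-substituted ring.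

**Compound list**

1 | methyl 4-bromo-3-hydroxybenzoate | COC(=O)c1ccc(Br)c(O)c1 | starting material
2 | methyl 4-bromo-3-(triisopropylsilyloxy)benzoate | COC(=O)c1ccc(Br)c(O[Si](C(C)C)(C(C)C)C(C)C)c1 | intermediate
3 | [4-bromo-3-(triisopropylsilyloxy)phenyl]methanol | OCc1ccc(Br)c(O[Si](C(C)C)(C(C)C)C(C)C)c1 | intermediate
4 | {[4-bromo-3-(triisopropylsilyloxy)benzyl]oxy}(tert-butyl)dimethylsilane | CC(C)(C)[Si](C)(C)OCc1ccc(Br)c(O[Si](C(C)C)(C(C)C)C(C)C)c1 | intermediate
5 | 4-methoxybenzyl alcohol | COc1ccc(CO)cc1 | starting material
6 | 2-chloro-N-methoxy-N-methylacetamide | CON(C)C(=O)CCl | starting material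
7 | sodium (4-methoxyphenyl)methanolate (formed in the flask) | COc1ccc(C[O-])cc1.[Na+] | intermediate
8 | N-methoxy-2-[(4-methoxybenzyl)oxy]-N-methylacetamide | COc1ccc(COCC(=O)N(C)OC)cc1 | intermediate
9 | [4-(tert-butyldimethylsilyloxymethyl)-2-(triisopropylsilyloxy)phenyl]lithium (formed in the flask) | [Li]c1ccc(CO[Si](C)(C)C(C)(C)C)cc1O[Si](C(C)C)(C(C)C)C(C)C | intermediate
10 | lithium 1-[4-(tert-butyldimethylsilyloxymethyl)-2-(triisopropylsilyloxy)phenyl]-1-[methoxy(methyl)amino]-2-[(4-methoxybenzyl)oxy]ethan-1-olate, racemic (formed in the flask) | COc1ccc(COCC([O-])(N(C)OC)c2ccc(CO[Si](C)(C)C(C)(C)C)cc2O[Si](C(C)C)(C(C)C)C(C)C)cc1.[Li+] | intermediate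
11 | 1-[4-(tert-butyldimethylsilyloxymethyl)-2-(triisopropylsilyloxy)phenyl]-2-[(4-methoxybenzyl)oxy]ethan-1-one | COc1ccc(COCC(=O)c2ccc(CO[Si](C)(C)C(C)(C)C)cc2O[Si](C(C)C)(C(C)C)C(C)C)cc1 | intermediate
12 | trimethylsulfoxonium iodide | C[S+](C)(C)=O.[I-] | starting material
13 | dimethylsulfoxonium methylide (formed in the flask) | CS(C)(=O)=C | intermediate
14 | (2S)-2-[4-(tert-butyldimethylsilyloxymethyl)-2-(triisopropylsilyloxy)phenyl]-1-(dimethylsulfoxonio)-3-[(4-methoxybenzyl)oxy]propan-2-olate, betaine (formed in the flask) | COc1ccc(COC[C@@]([O-])(c2ccc(CO[Si](C)(C)C(C)(C)C)cc2O[Si](C(C)C)(C(C)C)C(C)C)C[S+](C)(C)=O)cc1 | intermediate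
15 | (2R)-2-[4-(tert-butyldimethylsilyloxymethyl)-2-(triisopropylsilyloxy)phenyl]-2-{[(4-methoxybenzyl)oxy]methyl}oxirane | COc1ccc(COC[C@@]2(c3ccc(CO[Si](C)(C)C(C)(C)C)cc3O[Si](C(C)C)(C(C)C)C(C)C)CO2)cc1 | intermediate
16 | {(2S)-2-[4-(tert-butyldimethylsilyloxymethyl)-2-(triisopropylsilyloxy)phenyl]oxiran-2-yl}methanol | OC[C@@]1(c2ccc(CO[Si](C)(C)C(C)(C)C)cc2O[Si](C(C)C)(C(C)C)C(C)C)CO1 | intermediate
17 | {(2R)-2-[4-(tert-butyldimethylsilyloxymethyl)-2-(triisopropylsilyloxy)phenyl]oxiran-2-yl}methyl pentanoate | CCCCC(=O)OC[C@@]1(c2ccc(CO[Si](C)(C)C(C)(C)C)cc2O[Si](C(C)C)(C(C)C)C(C)C)CO1 | intermediate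
18 | caesium 5-(tert-butyldimethylsilyloxymethyl)-2-{(2R)-2-[(pentanoyloxy)methyl]oxiran-2-yl}phenolate (formed in the flask) | CCCCC(=O)OC[C@@]1(c2ccc(CO[Si](C)(C)C(C)(C)C)cc2[O-])CO1.[Cs+] | intermediate
19 | 5-(tert-butyldimethylsilyloxymethyl)-2-{(2R)-2-[(pentanoyloxy)methyl]oxiran-2-yl}phenyl 2-methylpropanoate | CCCCC(=O)OC[C@@]1(c2ccc(CO[Si](C)(C)C(C)(C)C)cc2OC(=O)C(C)C)CO1 | intermediate
20 | 5-(hydroxymethyl)-2-{(2R)-2-[(pentanoyloxy)methyl]oxiran-2-yl}phenyl 2-methylpropanoate (CNP0243215.1) | CCCCC(=O)OC[C@@]1(c2ccc(CO)cc2OC(=O)C(C)C)CO1 | target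

**Count and risks**

Total step count: 10. Longest linear sequence: 9 steps (steps 1, 2, 3, 5, 6, 7, 8, 9, 10 from compound 1); step 4 is a one-step side branch.

Steps most likely to fail:

1. Step 6 (the step labelled as a proposed new method). The catalyst may discriminate the two faces poorly, because the CH2O arm is larger than methyl and its ether oxygen can bind lanthanum or lithium and change how the ketone sits in the pocket. The hindered, ortho-silylated carbonyl may also react sluggishly, and the betaine alkoxide may take the TIPS group from the neighbouring aryl oxygen before the ring closes. The fallback uses known chemistry and gives up the ylide. It sets out from ketone 11: Wittig methylenation (Ph3PCH3Br, KOt-Bu, THF, 0 °C → rt) gives the 1,1-disubstituted alkene 2-[4-(tert-butyldimethylsilyloxymethyl)-2-(triisopropylsilyloxy)phenyl]allyl 4-methoxybenzyl ether F1. DDQ in buffered CH2Cl2 then frees the allylic alcohol 2-[4-(tert-butyldimethylsilyloxymethyl)-2-(triisopropylsilyloxy)phenyl]prop-2-en-1-ol F2. Sharpless asymmetric epoxidation (Ti(Oi-Pr)4, L-(+)-diisopropyl tartrate, t-BuOOH, 4 Å molecular sieves, CH2Cl2, −20 °C) should deliver oxygen to the face that this tartrate uses in turning allyl alcohol into (S)-glycidol; with the arene in the place of hydrogen this is the (S)-epoxy alcohol 16. The route is rejoined at 16 and continues with step 8.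

2. Step 9. The aryloxide set free beside the oxirane may open it (attack on the oxirane CH2, or quinone-methide-type heterolysis of the benzylic C–O bond) faster than the anhydride captures it. Fluoride may also strip the benzylic TBS group, whose alcohol would then be acylated. The fallback sets out from 17 and splits the exchange into two operations that never generate the aryloxide. TBAF buffered with acetic acid (THF, −20 → 0 °C) cleaves the aryl silyl ether to the neutral phenol {(2R)-2-[4-(tert-butyldimethylsilyloxymethyl)-2-hydroxyphenyl]oxiran-2-yl}methyl pentanoate F3. This is acylated at once with isobutyric anhydride and pyridine (CH2Cl2, −20 °C), which returns to the route at 19.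

3. Step 5. The hindered aryllithium may deprotonate the α-CH2 of the amide instead of adding to it, or the TIPS group may migrate from oxygen to the lithiated carbon before the amide is captured. The fallback sets out from 8 and 4 and replaces acyl substitution by carbonyl addition and oxidation. i-Bu2AlH (THF, −78 °C) reduces 8 to (4-methoxybenzyloxy)acetaldehyde F4. Aryllithium 9, made from 4 and n-BuLi as in step 5, adds to this more electrophilic partner at −78 °C to give the racemic carbinol 1-[4-(tert-butyldimethylsilyloxymethyl)-2-(triisopropylsilyloxy)phenyl]-2-[(4-methoxybenzyl)oxy]ethan-1-ol F5. Dess–Martin periodinane (NaHCO3, CH2Cl2, rt) oxidises it, which returns to the route at ketone 11.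

**Further compounds**

F1 | step 6 | 2-[4-(tert-butyldimethylsilyloxymethyl)-2-(triisopropylsilyloxy)phenyl]allyl 4-methoxybenzyl ether | COc1ccc(COCC(=C)c2ccc(CO[Si](C)(C)C(C)(C)C)cc2O[Si](C(C)C)(C(C)C)C(C)C)cc1
F2 | step 6 | 2-[4-(tert-butyldimethylsilyloxymethyl)-2-(triisopropylsilyloxy)phenyl]prop-2-en-1-ol | C=C(CO)c1ccc(CO[Si](C)(C)C(C)(C)C)cc1O[Si](C(C)C)(C(C)C)C(C)C
F3 | step 9 | {(2R)-2-[4-(tert-butyldimethylsilyloxymethyl)-2-hydroxyphenyl]oxiran-2-yl}methyl pentanoate | CCCCC(=O)OC[C@@]1(c2ccc(CO[Si](C)(C)C(C)(C)C)cc2O)CO1
F4 | step 5 | (4-methoxybenzyloxy)acetaldehyde | COc1ccc(COCC=O)cc1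
F5 | step 5 | 1-[4-(tert-butyldimethylsilyloxymethyl)-2-(triisopropylsilyloxy)phenyl]-2-[(4-methoxybenzyl)oxy]ethan-1-ol, racemic | COc1ccc(COCC(O)c2ccc(CO[Si](C)(C)C(C)(C)C)cc2O[Si](C(C)C)(C(C)C)C(C)C)cc1
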